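A flat first stretch of readings tempts one to see a wait followed by a steady rate, and that picture can mislead on a flask that changes temperature halfway.

| setting | north | west | south-east | dawn | midnight | dusk | spring |
|---|---|---|---|---|---|---|---|
| left-handed substrate | 0.25 M | 0.25 M | 0.25 M | 0.25 M | 0.25 M | 0.25 M | 0.25 M |
| right-handed substrate | 0.25 M | 0.25 M | 0.25 M | 0.25 M | 0.25 M | 0.25 M | 0.25 M |
| partner | 0.20 M | 0.45 M | 0.30 M | 0.300 M | 0.300 M | 0.300 M | 0.300 M |
| protic impurity | 5 mM | 5 mM | 10 mM | 5.00 mM | 5.00 mM | 5.00 mM | 5.00 mM |
| precatalyst | 2.3 mM | 2.3 mM | 2.3 mM | 2.3 mM | 2.3 mM | 2.3 mM | 2.3 mM |
| temperature | −5 °C | 17 °C | −5 °C | 25 °C | −15 °C | 5 °C |  |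
| remark | run made earlier | run made earlier | run made earlier |  |  |  | at −15 °C until 25 min, from then on at 25 °C |
| time |  |  |  | 50 min | 50 min | 50 min | 50 min |

| north: time / min | north: left-handed product / % | west: time / min | west: left-handed product / % | south-east: time / min | south-east: left-handed product / % |
|---|---|---|---|---|---|
| 20.0 | 0 | 12.0 | 1.4 | 20.0 | 0 |
| 40.0 | 0 | 25.0 | 4.7 | 40.0 | 0 |
| 80.0 | 0.1 | 40.0 | 10.2 | 80.0 | 0.2 |
| 240 | 1.2 | 50.0 | 12.5 | 240 | 4.2 |

(standard deviation of a reading: 0.5 percentage points)

- catalyst is single-handed; left-handed substrate and right-handed substrate are mirror images of each other, charged as a racemate, each of them at the stated concentration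
- the analysis behind the earlier runs scatters by 0.5 percentage points, standard deviation

* the flask that comes out highest in amount of left-handed product, in percent of the left-handed substrate and right-handed substrate together charged, or "all alike" when all lie within 1.5 percentage points (dawn / midnight / dusk / spring / all alike)
* left-handed product at the end, in percent of the left-handed substrate and right-handed substrate together charged, dawn
* left-handed product at the end, in percent of the left-handed substrate and right-handed substrate together charged, midnight
* left-handed product at the end, in percent of the left-handed substrate and right-handed substrate together charged, dusk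
* left-handed product at the end, in percent of the left-handed substrate and right-handed substrate together charged, spring

Two views stand against each other. Gate says the partner must first clear the protic impurity, and product then runs at a steady rate. So in spring the cold half pays the wait and the warm half runs at full speed. Ramp says catalyst grows steadily from precatalyst, so product grows as the square of time. So in spring the warm half starts its ramp afresh.

Ramp needs one quantity. South-east gives 1170 min for the ramp time, the time of a reading divided by the square root of its product fraction. On a pure ramp the time of reading drops out of it, and the product fraction is the square of time over ramp time. South-east over north reads 3.50, and the scatter allows 2.18. The partner ratio squared is 2.25, so I take partner squared and set the impurity aside.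

With partner squared, the ramp time goes as one over partner. West at 25.0 min, scaled to the partner of south-east, gives 173 min. The two numbers give an apparent activation temperature of 13500 K. So my ramp time is 3110 min for midnight and 92.5 min for dawn.

My reckoning then gives 0.0258 % for midnight and 1.12 % for dusk. Dawn has a bare ramp of 29.2 %. But the last west reading is 0.665 of what its own ramp gives, so I scale dawn to 19.4 %. Spring gets 7.30 % from its warm half.

Gate takes the west slope from 25.0 min to 40.0 min, scales it by partner and by the same lift, and gives spring 21.4 %.

The forecast took the side of Ramp, saying “the cold half does almost nothing”, and differed from my figures: dawn highest, with 20 % for dawn, 0.05 % for midnight, 1 % for dusk and 8 % for spring.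

The flasks give 16.0 % for dawn, 0.0255 % for midnight, 1.10 % for dusk and 6.21 % for spring, with dawn highest. Spring stands below the figure of Gate.

    partner → decomposition product (k = 7.29 × 10⁻⁵ min⁻¹, Ea = 107 kJ mol⁻¹)
    partner + precatalyst → catalyst + spent reagent (k = 0.0320 L mol⁻¹ min⁻¹, Ea = 75.0 kJ mol⁻¹)
    partner + catalyst + left-handed substrate → catalyst + left-handed product (k = 78.7 L² mol⁻² min⁻¹, Ea = 39.0 kJ mol⁻¹)
    partner + protic impurity → quenched reagent (k = 6.73 L mol⁻¹ min⁻¹, Ea = 54.0 kJ mol⁻¹)
    partner + catalyst + right-handed substrate → catalyst + right-handed product (k = 33.1 L² mol⁻² min⁻¹, Ea = 46.0 kJ mol⁻¹)
    (constants at 25 °C)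

The picture of Gate fits the cold early stretch of one flask. The neighbour is midnight read at 20 min. The ramp time of midnight, 3110 min, gives 0.00414 % there, less than the scatter of 0.5 percentage points. In that neighbour, left-handed product reads 0 % with 25 % of the protic impurity still there, as a wait looks, yet catalyst already stands at 0.175 % of its charge.

The data were generated by integration for substances that don't exist; the scatter is artificial.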